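**Retrosynthetic overview**

1. Feature: in ring B (C5–C10) the adjacent stereocentres C9 and C10 hold the C11 chain trans to the C20 methyl and cis to C1, which is the relation of the two carbons of an (E)-2,3-disubstituted enal; the decalin is cis-fused (H5 cis to C20). Labdane numbering: ring A = C1–C5 and C10; C17 on C8; C18/C19 on C4; C20 on C10; side chain C11–C16.
2. Ring B first: C8–C9 and C5–C10 by an enantioselective Diels–Alder reaction of enal 11 (CHO = C20) with the 1-carbamato-3-siloxybutadiene 17, unmasked to the C5=C6–C7 enone 19.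
3. Ring A second: C4–C5 by hydrogen-atom-transfer radical addition of the C3=C4 alkene to C5 of the enone, after C8 has taken up methyl and hydroxyl through the α′-enolate.
4. Enal 11: directed aldol condensation of the aldimine of 6-methylhept-5-enal (C20, C10, C1–C4, C18, C19) with the ozonolysis aldehyde of (S)-citronellyl pivalate (C9, C11–C16; brings C13).
5. Endgame: C20 CHO → CH3 through the iodide, C7 C=O → CH2 by Barton–McCombie deoxygenation, pivalate → acetate.

Key step: step 8

Assumption: acetaldehyde N-tert-butylimine (5) is treated as a purchasable reagent, and the (R,R) antipode of the chromium complex is written as the one that leaves the C10-Si face of the enal open; this sense is to be confirmed in the first run, the (S,S) complex being equally accessible.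

**Route**

Step 1
Reactants: 1 (S)-citronellol
Product: 2 (S)-citronellyl pivalate
Conditions: t-BuCOCl, pyridine, DMAP (cat.), CH2Cl2, 0 °C → rt
Reagents that add atoms: pivaloyl chloride, CC(C)(C)C(Cl)=O
Why: Esterification of the primary alcohol by the acid chloride under nucleophilic catalysis gives an ester without α-hydrogen that should survive the later amide bases and aqueous HF.

Step 2
Reactants: 2 (S)-citronellyl pivalate
Product: 4 (S)-3-methyl-6-oxohexyl pivalate, via ozonide 3 (not isolated)
Conditions: O3, CH2Cl2, −78 °C; then PPh3, −78 °C → rt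
Reagents that add atoms: ozone, [O-][O+]=O
Why: Ozonolysis with reductive work-up cleaves the trisubstituted alkene to the aldehyde (future C9) and acetone, and the C13 stereocentre, three bonds away, is not touched.

Step 3
Reactants: 5 acetaldehyde N-tert-butylimine; 6 5-bromo-2-methylpent-2-ene
Product: 8 N-tert-butyl-6-methylhept-5-en-1-imine, via lithiated aldimine 7 (not isolated)
Conditions: LiN(i-Pr)2, THF, −78 → 0 °C; then 6, −78 °C → rt
Reagents that add atoms: none
Why: Metalloenamine alkylation, in which the lithiated aldimine displaces the primary bromide (SN2) and the bulky N-substituent holds the reaction at monoalkylation.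

Step 4
Reactants: 8 N-tert-butyl-6-methylhept-5-en-1-imine; 4 (S)-3-methyl-6-oxohexyl pivalate
Product: 11 (3S,6E)-7-formyl-3,11-dimethyldodeca-6,10-dien-1-yl pivalate, via lithium azaenolate 9 (not isolated), via lithium aldolate 10 (not isolated)
Conditions: LiN(i-Pr)2, THF, −78 → 0 °C; then 4, −78 °C; then aq. oxalic acid, THF, rt → 50 °C
Reagents that add atoms: water, O
Why: Directed aldol condensation of the Wittig type, in which the azaenolate adds to the aldehyde faster than it deprotonates it and acid hydrolysis of the β-oxido imine with loss of water gives the conjugated enal, whose E geometry (C11 trans to CHO) is the thermodynamic one under the equilibrating acid conditions.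

Step 5
Reactants: 12 (E)-4-methoxybut-3-en-2-one
Product: 13 (Z)-4-(benzylamino)but-3-en-2-one
Conditions: BnNH2, CH2Cl2, rt
Reagents that add atoms: benzylamine, NCc1ccccc1
Why: Conjugate addition–elimination of the amine on the β-methoxy enone gives the hydrogen-bonded vinylogous amide.

Step 6
Reactants: 13 (Z)-4-(benzylamino)but-3-en-2-one
Product: 15 methyl benzyl[(E)-3-oxobut-1-enyl]carbamate, via sodium salt 14 (not isolated)
Conditions: NaN(SiMe3)2, THF, −78 °C; then ClCO2Me, −78 → 0 °C
Reagents that add atoms: methyl chloroformate, COC(Cl)=O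
Why: N-Acylation of the deprotonated vinylogous amide gives the vinylogous imide, which lowers the basicity of nitrogen so that the later diene and its cycloadduct tolerate a cationic Lewis acid.

Step 7
Reactants: 15 methyl benzyl[(E)-3-oxobut-1-enyl]carbamate
Product: 17 methyl benzyl[(E)-3-(tert-butyldimethylsilyloxy)buta-1,3-dienyl]carbamate, via sodium enolate 16 (not isolated)
Conditions: NaN(SiMe3)2, THF, −78 °C; then t-BuMe2SiCl, −78 °C → rt
Reagents that add atoms: tert-butyldimethylsilyl chloride, CC(C)(C)[Si](C)(C)Cl
Why: Kinetic enolisation of the methyl ketone and O-silylation (silyl enol ether formation) give the 1-amino-3-siloxydiene with the E enamide geometry kept.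

Step 8
Reactants: 11 (3S,6E)-7-formyl-3,11-dimethyldodeca-6,10-dien-1-yl pivalate; 17 methyl benzyl[(E)-3-(tert-butyldimethylsilyloxy)buta-1,3-dienyl]carbamate
Product: 19 C20-formyl ring B enone, via cycloadduct 18 (not isolated)
Conditions: (R,R)-(salen)Cr(SbF6) (10 mol%; salen = N,N′-bis(3,5-di-tert-butylsalicylidene)cyclohexane-1,2-diamine dianion), 4 Å molecular sieves, CH2Cl2, −20 °C → rt; then aq. HF, MeCN, 0 °C → rt
Reagents that add atoms: none
Why: Proposed new method: the cationic chromium complex binds the formyl oxygen of 11 and the diene adds in a concerted but asynchronous [4+2] cycloaddition, its CH2 terminus bonding to the β-carbon C9 ahead of the bonding of the nitrogen-bearing terminus to C10; the closest known reaction is the (salen)Cr(SbF6)-catalysed Diels–Alder reaction of 1-carbamato-3-siloxybutadienes with α-substituted acroleins, which is here asked to accept an enal that also carries a β-alkyl group. Ring B (C5–C10) is closed as the six-membered ring of this intermolecular cycloaddition, with C8–C9 and C5–C10 formed on one face of the dienophile. C9 and C10 are the new stereocentres: their relative configuration (C11 trans to C20 and cis to C1) is copied from the E geometry of 11 by the suprafacial addition whichever endo or exo mode is followed, and their absolute configuration is set by the salen ligand, which must leave the C10-Si/C9-Re face open. The step needs enantioface selection, the regiochemistry that the nitrogen and oxygen donors impose by polarising the diene towards its CH2 terminus, and addition across C=C in place of hetero-Diels–Alder addition to C=O, which the α-branched, s-trans bound enal is expected to favour. Aqueous HF then cleaves the silyl enol ether and the β-carbamate is lost from the resulting ketone through its enol, which removes C5 as a stereocentre and leaves the C5=C6–C7 enone of 19.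

Step 9
Reactants: 19 C20-formyl ring B enone
Product: 20 C20-hydroxymethyl ring B enone
Conditions: NaBH4, MeOH/CH2Cl2, −78 °C
Reagents that add atoms: none
Why: Chemoselective hydride reduction, since at −78 °C the aldehyde should be reduced far faster than the conjugated and less electrophilic enone carbonyl.

Step 10
Reactants: 20 C20-hydroxymethyl ring B enone
Product: 21 C20-iodomethyl ring B enone
Conditions: PPh3, I2, imidazole, toluene, 80 °C
Reagents that add atoms: iodine, II
Why: Appel-type iodination through the alkoxyphosphonium salt, which iodide displaces at the neopentyl carbon on heating; the iodide is installed now because it has no β-hydrogen and no SN2 path towards the amide bases ahead, and because a C20 oxygen could not be activated later beside the cis C8 hydroxyl without ether formation.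

Step 11
Reactants: 21 C20-iodomethyl ring B enone
Product: 23 8-methyl C20-iodomethyl enone, via lithium dienolate 22 (not isolated)
Conditions: LiN(i-Pr)2, THF, −78 °C; then MeI, DMPU, −78 → −20 °C
Reagents that add atoms: iodomethane, CI
Why: Kinetic α′-deprotonation (C8 is the only enolisable position, C10 being quaternary) and C-methylation of the cross-conjugated dienolate (enolate alkylation); the C8 configuration does not matter because the centre is enolised again in step 12.

Step 12
Reactants: 23 8-methyl C20-iodomethyl enone
Product: 25 8-hydroxy-8-methyl C20-iodomethyl enone, via potassium dienolate 24 (not isolated)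
Conditions: KN(SiMe3)2, THF, −78 → −40 °C; then 2-(phenylsulfonyl)-3-phenyloxaziridine, −78 °C; then AcOH, −78 °C
Reagents that add atoms: 2-(phenylsulfonyl)-3-phenyloxaziridine, O=S(=O)(c1ccccc1)N1OC1c1ccccc1
Why: Enolate hydroxylation by oxygen transfer from the N-sulfonyloxaziridine: the tetrasubstituted dienolate is attacked on the face opposite the C11 chain of the neighbouring C9 (the C1 chain on C10 lies on the same blocked face), which places OH trans to C11 and cis to C20, and the cold acidic quench protonates the tertiary alkoxide before it can displace the neighbouring iodide.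

Step 13
Reactants: 25 8-hydroxy-8-methyl C20-iodomethyl enone
Product: 26 cis-fused 20-iodo-8-hydroxy-7-oxolabdan-15-yl pivalate
Conditions: Fe(acac)3 (30 mol%), PhSiH3, EtOH/ethylene glycol, 60 °C
Reagents that add atoms: none
Why: Hydrogen-atom transfer from an iron hydride to the C3=C4 alkene gives the tertiary C4 radical, which adds 6-exo-trig to the enone β-carbon C5 (reductive olefin–enone coupling of the Giese type) from the face of its own anchor C1 on the neighbouring C10, so that ring A closes cis-fused with H5 cis to C20 before the α-keto radical is reduced and protonated.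

Step 14
Reactants: 26 cis-fused 20-iodo-8-hydroxy-7-oxolabdan-15-yl pivalate
Product: 27 cis-fused 8-hydroxy-7-oxolabdan-15-yl pivalate
Conditions: Bu3SnH, AIBN (cat.), toluene, 80 °C
Reagents that add atoms: none
Why: Radical chain dehalogenation, in which the stannyl radical abstracts iodine and the neopentyl C20 radical, which no longer has a neighbouring alkene to rearrange onto, takes hydrogen from the stannane.

Step 15
Reactants: 27 cis-fused 8-hydroxy-7-oxolabdan-15-yl pivalate
Product: 28 cis-fused labdane-7,8,15-triol
Conditions: LiAlH4, THF, 0 °C → rt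
Reagents that add atoms: none
Why: Hydride reduction of the C7 ketone and reductive cleavage of the pivalate in one operation; the C7 configuration (hydride expected from the convex face, giving mainly the alcohol trans to the C8 hydroxyl) does not matter because C7 becomes CH2.

Step 16
Reactants: 28 cis-fused labdane-7,8,15-triol
Product: 29 cis-fused 7,8-dihydroxylabdan-15-yl acetate
Conditions: AcCl, 2,4,6-collidine, CH2Cl2, −78 °C
Reagents that add atoms: acetyl chloride, CC(Cl)=O
Why: Selective acylation, since at −78 °C with the hindered pyridine base only the primary C15 hydroxyl should react, the C7 hydroxyl being flanked by the fully substituted C8 and the C8 hydroxyl being tertiary.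

Step 17
Reactants: 29 cis-fused 7,8-dihydroxylabdan-15-yl acetate
Product: 30 7-O-phenoxythiocarbonyl derivative of 29
Conditions: PhOC(S)Cl, pyridine, DMAP (cat.), CH2Cl2, 0 °C → rt
Reagents that add atoms: O-phenyl chlorothionoformate, S=C(Cl)Oc1ccccc1
Why: Thioacylation of the secondary C7 hydroxyl under nucleophilic catalysis prepares the Barton–McCombie deoxygenation, while the tertiary hydroxyl is too hindered to be acylated.

Step 18
Reactants: 30 7-O-phenoxythiocarbonyl derivative of 29
Product: 31 (5S,8R,9R,10R,13S)-8-hydroxylabdan-15-yl acetate (target)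
Conditions: Bu3SnH, AIBN (cat.), toluene, 100 °C
Reagents that add atoms: none
Why: Barton–McCombie deoxygenation, in which the stannyl radical adds to C=S, C–O scission releases the secondary C7 radical and the stannane reduces it, with the neighbouring tertiary hydroxyl, the acetate and all stereocentres untouched.

**Compound list**

1 | (S)-citronellol | OCC[C@@H](C)CCC=C(C)C | starting material
2 | (S)-citronellyl pivalate | CC(C)(C)C(=O)OCC[C@@H](C)CCC=C(C)C | intermediate
3 | ozonide of 2 (5,5-dimethyl-1,2,4-trioxolane) | CC(C)(C)C(=O)OCC[C@@H](C)CCC1OOC(C)(C)O1 | intermediate (not isolated)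
4 | (S)-3-methyl-6-oxohexyl pivalate | CC(C)(C)C(=O)OCC[C@@H](C)CCC=O | intermediate
5 | acetaldehyde N-tert-butylimine | C/C=N/C(C)(C)C | starting material
6 | 5-bromo-2-methylpent-2-ene | CC(C)=CCCBr | starting material
7 | lithiated aldimine (lithium N-tert-butyl-N-vinylamide) | [Li]N(C=C)C(C)(C)C | intermediate (not isolated)
8 | N-tert-butyl-6-methylhept-5-en-1-imine | CC(C)=CCCC/C=N/C(C)(C)C | intermediate
9 | lithium azaenolate of 8 | [Li]N(C=CCCC=C(C)C)C(C)(C)C | intermediate (not isolated)
10 | lithium aldolate (β-oxido imine, mixture at the two new carbons) | CC(C)(C)C(=O)OCC[C@@H](C)CCC(O[Li])C(CCC=C(C)C)/C=N/C(C)(C)C | intermediate (not isolated)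
11 | (3S,6E)-7-formyl-3,11-dimethyldodeca-6,10-dien-1-yl pivalate (enal, CHO = C20) | CC(C)(C)C(=O)OCC[C@@H](C)CC/C=C(/C=O)CCC=C(C)C | intermediate (key-step precursor)
12 | (E)-4-methoxybut-3-en-2-one | CO/C=C/C(C)=O | starting material
13 | (Z)-4-(benzylamino)but-3-en-2-one | CC(=O)/C=C\NCc1ccccc1 | intermediate
14 | sodium salt of 13 | CC(=O)C=CN([Na])Cc1ccccc1 | intermediate (not isolated)
15 | methyl benzyl[(E)-3-oxobut-1-enyl]carbamate | COC(=O)N(Cc1ccccc1)/C=C/C(C)=O | intermediate
16 | sodium enolate of 15 | C=C(O[Na])/C=C/N(Cc1ccccc1)C(=O)OC | intermediate (not isolated)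
17 | methyl benzyl[(E)-3-(tert-butyldimethylsilyloxy)buta-1,3-dienyl]carbamate | C=C(O[Si](C)(C)C(C)(C)C)/C=C/N(Cc1ccccc1)C(=O)OC | intermediate (key-step precursor)
18 | cycloadduct: C5 carbamate (endo/exo mixture), C6=C7 silyl enol ether, C10 formyl | CC(C)(C)C(=O)OCC[C@@H](C)CC[C@@H]1[C@](C=O)(CCC=C(C)C)C(N(Cc2ccccc2)C(=O)OC)C=C(O[Si](C)(C)C(C)(C)C)C1 | intermediate (not isolated)
19 | C20-formyl ring B enone: 4-formyl-4-(4-methylpent-3-enyl)cyclohex-2-enone with the (S)-3-methyl-5-pivaloyloxypentyl chain at C9, trans to CHO and cis to the pentenyl chain | CC(C)(C)C(=O)OCC[C@@H](C)CC[C@@H]1[C@](C=O)(CCC=C(C)C)C=CC(=O)C1 | intermediate (key-step product)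
20 | C20-hydroxymethyl ring B enone | CC(C)(C)C(=O)OCC[C@@H](C)CC[C@@H]1[C@](CO)(CCC=C(C)C)C=CC(=O)C1 | intermediate
21 | C20-iodomethyl ring B enone | CC(C)(C)C(=O)OCC[C@@H](C)CC[C@@H]1[C@](CI)(CCC=C(C)C)C=CC(=O)C1 | intermediate
22 | lithium dienolate of 21 (C7–O, C7=C8) | CC(C)(C)C(=O)OCC[C@@H](C)CC[C@@H]1[C@](CI)(CCC=C(C)C)C=CC(O[Li])=C1 | intermediate (not isolated)
23 | 8-methyl C20-iodomethyl enone (C8 epimers) | CC(C)(C)C(=O)OCC[C@@H](C)CC[C@@H]1[C@](CI)(CCC=C(C)C)C=CC(=O)C1C | intermediate
24 | potassium dienolate of 23 | CC(C)(C)C(=O)OCC[C@@H](C)CC[C@@H]1[C@](CI)(CCC=C(C)C)C=CC(O[K])=C1C | intermediate (not isolated)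
25 | 8-hydroxy-8-methyl C20-iodomethyl enone (8-OH trans to C11, cis to C20) | CC(C)(C)C(=O)OCC[C@@H](C)CC[C@@H]1[C@](CI)(CCC=C(C)C)C=CC(=O)[C@@]1(C)O | intermediate
26 | cis-fused 20-iodo-8-hydroxy-7-oxolabdan-15-yl pivalate (H5 cis to C20) | CC(C)(C)C(=O)OCC[C@@H](C)CC[C@@H]1[C@]2(CI)CCCC(C)(C)[C@@H]2CC(=O)[C@@]1(C)O | intermediate
27 | cis-fused 8-hydroxy-7-oxolabdan-15-yl pivalate | CC(C)(C)C(=O)OCC[C@@H](C)CC[C@@H]1[C@]2(C)CCCC(C)(C)[C@@H]2CC(=O)[C@@]1(C)O | intermediate
28 | cis-fused labdane-7,8,15-triol (C7 epimers) | OCC[C@@H](C)CC[C@@H]1[C@]2(C)CCCC(C)(C)[C@@H]2CC(O)[C@@]1(C)O | intermediate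
29 | cis-fused 7,8-dihydroxylabdan-15-yl acetate (C7 epimers) | CC(=O)OCC[C@@H](C)CC[C@@H]1[C@]2(C)CCCC(C)(C)[C@@H]2CC(O)[C@@]1(C)O | intermediate
30 | 7-O-phenoxythiocarbonyl derivative of 29 (C7 epimers) | CC(=O)OCC[C@@H](C)CC[C@@H]1[C@]2(C)CCCC(C)(C)[C@@H]2CC(OC(=S)Oc3ccccc3)[C@@]1(C)O | intermediate
31 | (5S,8R,9R,10R,13S)-8-hydroxylabdan-15-yl acetate | CC(=O)OCC[C@@H](C)CC[C@@H]1[C@]2(C)CCCC(C)(C)[C@@H]2CC[C@@]1(C)O | target

**Step count**

Total steps: 18. Longest linear sequence: 14 steps (1, 2, 4, 8–18; equally 5–18).

**Steps most likely to fail**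

1. Step 8 (Proposed new method). The α- and β-alkyl groups of the enal may slow the cycloaddition so far that diene decomposition, hetero-Diels–Alder addition at the formyl group or a poorly face-selective background pathway take over. The fallback is auxiliary control in a thermal cycloaddition, a known reaction type of 1-amino-3-siloxydienes; it sets out from 12 (with 11) and comes back at 19. Compound 12 is condensed with (2S,5S)-2,5-diphenylpyrrolidine (MeOH, rt) to the vinylogous amide (E)-4-[(2S,5S)-2,5-diphenylpyrrolidin-1-yl]but-3-en-2-one F1. KN(SiMe3)2 and t-BuMe2SiCl (THF, −78 °C) give the C2-symmetric aminosiloxydiene F2. This is heated with 11 in toluene without Lewis acid to the auxiliary-bearing cycloadduct F3, in which a phenyl ring screens one diene face. Aqueous HF in MeCN then releases 19 and the pyrrolidine. The auxiliary antipode is the one whose open diene face meets the C10-Si face of 11 (drawn as 2S,5S; the antipode otherwise).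

2. Step 12. Oxygen transfer to the tetrasubstituted dienolate may discriminate poorly between the faces, because the C20 CH2I group sits 1,3 to C8 on the face to be attacked, or enolisation of the hindered C8–H may stall. The fallback moves oxygenation behind ring closure so that the folded cis-decalin selects the face; it sets out from 23 and comes back at 27. Compound 23 is cyclised under the conditions of step 13 to the 8-methyl decalone iodide F4. Bu3SnH/AIBN gives the 8-methyl decalone F5. Me3SiCl/NaI/Et3N (MeCN) gives the more substituted C7=C8 trimethylsilyl enol ether F6. Rubottom oxidation (m-CPBA, NaHCO3, CH2Cl2, 0 °C; then aq. HF, MeCN) should deliver oxygen to C8 from the convex face opposite C11, giving 27.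

3. Step 17. The new thionocarbonate may close onto the neighbouring tertiary C8 hydroxyl to a cyclic thionocarbonate, whose tin reduction would break the C8–O bond, or thioacylation at the hindered C7 hydroxyl may be slow. The fallback removes the C7 oxygen without a C7 alcohol; it sets out from 27 and comes back at 31. Compound 27 with KN(SiMe3)2 (2.2 equiv) and PhNTf2 (THF, −78 °C) gives the C6=C7 enol triflate F7, C6 being the only enolisable position. Pd(OAc)2/PPh3 with HCO2H and Bu3N (DMF, 60 °C) reduces it to the 6-ene F8. H2 over palladium on carbon (EtOAc) gives the saturated pivalate F9, and LiAlH4 (THF) gives the 8,15-diol F10. AcCl/2,4,6-collidine (CH2Cl2, −78 °C) then gives the target 31.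

**Further compounds**

F1 | step 8 | (E)-4-[(2S,5S)-2,5-diphenylpyrrolidin-1-yl]but-3-en-2-one | CC(=O)/C=C/N1[C@H](c2ccccc2)CC[C@H]1c1ccccc1
F2 | step 8 | (E)-1-[(2S,5S)-2,5-diphenylpyrrolidin-1-yl]-3-(tert-butyldimethylsilyloxy)buta-1,3-diene | C=C(O[Si](C)(C)C(C)(C)C)/C=C/N1[C@H](c2ccccc2)CC[C@H]1c1ccccc1
F3 | step 8 | auxiliary-bearing cycloadduct (C5 pyrrolidinyl, C6=C7 silyl enol ether, C10 formyl) | CC(C)(C)C(=O)OCC[C@@H](C)CC[C@@H]1[C@](C=O)(CCC=C(C)C)C(N2[C@H](c3ccccc3)CC[C@H]2c2ccccc2)C=C(O[Si](C)(C)C(C)(C)C)C1
F4 | step 12 | cis-fused 20-iodo-7-oxolabdan-15-yl pivalate (C8 epimers) | CC(C)(C)C(=O)OCC[C@@H](C)CC[C@@H]1[C@]2(CI)CCCC(C)(C)[C@@H]2CC(=O)C1C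
F5 | step 12 | cis-fused 7-oxolabdan-15-yl pivalate (C8 epimers) | CC(C)(C)C(=O)OCC[C@@H](C)CC[C@@H]1[C@]2(C)CCCC(C)(C)[C@@H]2CC(=O)C1C
F6 | step 12 | C7=C8 trimethylsilyl enol ether of F5 | CC(C)(C)C(=O)OCC[C@@H](C)CC[C@@H]1[C@]2(C)CCCC(C)(C)[C@@H]2CC(O[Si](C)(C)C)=C1C
F7 | step 17 | C6=C7 enol triflate of 27 | CC(C)(C)C(=O)OCC[C@@H](C)CC[C@@H]1[C@]2(C)CCCC(C)(C)[C@@H]2C=C(OS(=O)(=O)C(F)(F)F)[C@@]1(C)O
F8 | step 17 | cis-fused 8-hydroxylabd-6-en-15-yl pivalate | CC(C)(C)C(=O)OCC[C@@H](C)CC[C@@H]1[C@]2(C)CCCC(C)(C)[C@@H]2C=C[C@@]1(C)O
F9 | step 17 | cis-fused 8-hydroxylabdan-15-yl pivalate | CC(C)(C)C(=O)OCC[C@@H](C)CC[C@@H]1[C@]2(C)CCCC(C)(C)[C@@H]2CC[C@@]1(C)O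
F10 | step 17 | cis-fused labdane-8,15-diol | OCC[C@@H](C)CC[C@@H]1[C@]2(C)CCCC(C)(C)[C@@H]2CC[C@@]1(C)O
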